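(All constants were chosen freely; the rest is arithmetic.)

- A ratio can say what a clock cannot: we divide the rate of the back step of the first reaction by the rate of its forward step, which gives [target]/(K[starting material][reagent]), where K is the equilibrium constant at that flask's temperature. Time has dropped out, and we call this number the back-to-forward ratio. Where it is small, a simple forward count can be trusted; at one, net making of target stops.

in all of them: starting material 37 mM; reagent 92.5 mM; second substrate 7.40 mM; time 12 min

| charge | temperature |
|---|---|
| gamma | 45 °C |
| beta | 5 °C |
| alpha | −15 °C |
| delta | 25 °C |

    starting material + reagent ⇌ target (K1 = 9.2 M⁻¹, k1 = 1.1 M⁻¹ min⁻¹, Ea1 = 56.0 kJ mol⁻¹, ΔH1 = −10.0 kJ mol⁻¹)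
    second substrate + reagent → second product (k2 = 3.9 M⁻¹ min⁻¹, Ea2 = 62.0 kJ mol⁻¹)
    reagent + target → over-reaction product (k3 = 0.040 M⁻¹ min⁻¹, Ea3 = 62.0 kJ mol⁻¹)
    (constants at 5 °C)

- the constants hold at 5 °C; other temperatures follow from the activation energies and enthalpies

- the flask that comes out highest in amount of target, in percent of the starting material charged, or "all alike" when all lie within 1.5 percentage points (gamma / beta / alpha / delta / all alike)
- target at the end, in percent of the starting material charged, gamma
- target at the end, in percent of the starting material charged, beta
- target at the end, in percent of the starting material charged, alpha
- target at the end, in percent of the starting material charged, delta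

- We begin with alpha and beta, which have equal charges but different temperatures. Cooling raises K from 9.2 M⁻¹ in beta to 12.9 M⁻¹ in alpha.
- Suppose the reagent first loses 7.40 mM to the second substrate. Equilibrium then allows 39.4% target in beta and 46.6% in alpha, so alpha has the higher ceiling.
- But cooling also slows the forward step, whose constant falls to 0.169 M⁻¹ min⁻¹ in alpha. We count forward alone, with the reagent held at its charge in the exponent. In 12 min this gives alpha 17.1% target.
- Putting that amount into the back-to-forward ratio for alpha gives 0.186. This is below one, so the count stands roughly and alpha is under kinetic control.
- The same count for beta gives 70.5% target and a ratio of 3.91. This is above one, and that count lies beyond the ceiling of 39.4%, so we expect beta to end close to its ceiling, under thermodynamic control.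
- The warmer flasks have lower ceilings, 33.4% in delta and 28.5% in gamma. The forward count for alpha also stands below the ceiling of beta, so our choice is beta, and our hand reckoning stops there.
- The forecast chose beta, calling it “the best compromise”, with 15% for alpha, 36.5% for beta, 30.5% for delta and 19.5% for gamma.
- The simulation gives beta as highest, with 15.0% for alpha, 36.4% for beta, 30.1% for delta and 19.2% for gamma.
- From the alpha readings at 12.0 min, the ratio is 0.164, against the 0.186 we reckoned. The neighbouring flask is alpha left until 30 min, with nothing else changed. The forward count for it gives 37.4% target, and with that amount the ratio rises to 0.589. The neighbouring flask holds 28.4% target.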